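The plan rests on forming the C7–O bond last, on an intact 5-oxygenated 3-methoxyflavone. In ring A of such a flavone, C7–H is the only aromatic C–H flanked by two C–H carbons (C6 and C8); C6–H, C8–H and all ring B C–H bonds lie next to a substituent. A sterically governed C–H borylation with [Ir(OMe)(cod)]2, followed by NaBO3 oxidation in the same flask, should therefore turn C7–H into C7–OH in one operation. The substrate is 3-methoxy-4'-prenyloxyflavone with a triisopropylsilyl ether on O5, built from resorcinol by directed lithiation, Weinreb acylation and Baker–Venkataraman ring construction. The prenyl ether is attached only after the acid step, and TBAF frees O5 at the end.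

Key step: step 9

Remarks on the chemistry:
- Assumption: "prenyl" is 3-methylbut-2-en-1-yl, bound through oxygen to C4' of ring B. The target has no stereocentre and no E/Z element.
- An aryl prenyl ether does not tolerate hot mineral acid, so O4' is prenylated after the acid-mediated closure of ring C. At that point the hydrogen-bonded 5-OH does not compete.
- O5 carries a triisopropylsilyl ether in the key step. It screens C6–H, has no unhindered C–H of its own, and leaves with fluoride, so the prenyl ether never meets acid.

Step 1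
Reactants: 1 resorcinol
Product: 2 1,3-bis(methoxymethoxy)benzene
Conditions: NaH, MOMCl, DMF, 0 °C → rt
Reagents that add atoms: chloromethyl methyl ether (MOMCl), COCCl
Why: Double Williamson-type O-alkylation of the bis-phenoxide by the reactive α-chloro ether gives the bis-acetal, whose two OCH2OMe groups will direct lithiation to the carbon between them.

Step 2
Reactants: 2 1,3-bis(methoxymethoxy)benzene; 3 N,2-dimethoxy-N-methylacetamide
Product: 5 1-[2,6-bis(methoxymethoxy)phenyl]-2-methoxyethan-1-one, via aryllithium 4 (not isolated)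
Conditions: n-BuLi, THF, 0 °C; then 3, −78 °C → 0 °C; aq. NH4Cl
Reagents that add atoms: none
Why: Directed ortho-metalation, in which both acetal oxygens chelate lithium so that only C2 between them is deprotonated, followed by a single acylation of the aryllithium by the N-methoxy-N-methylamide (Weinreb ketone synthesis), which cannot over-add.

Step 3
Reactants: 5 1-[2,6-bis(methoxymethoxy)phenyl]-2-methoxyethan-1-one
Product: 6 1-[2-hydroxy-6-(methoxymethoxy)phenyl]-2-methoxyethan-1-one
Conditions: I2 (10 mol%), MeOH, rt, stopped when 5 is consumed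
Reagents that add atoms: none
Why: Mild acid-catalysed acetal exchange with methanol (HI formed in situ) removes one MOM group, and the freed phenol then hydrogen-bonds to the ketone, which slows loss of the second ortho acetal, so the selective mono-deprotection known for ortho-MOM aryl ketones should result.

Step 4
Reactants: 7 methyl 4-hydroxybenzoate
Product: 9 4-(methoxymethoxy)benzoic acid, via methyl ester 8 (not isolated)
Conditions: NaH, MOMCl, THF/DMF, 0 °C → rt; then LiOH, MeOH/H2O, 50 °C; cold 1 M HCl to pH 4
Reagents that add atoms: chloromethyl methyl ether (MOMCl), COCCl; lithium hydroxide LiOH, [Li+].[OH-]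
Why: Williamson-type O-alkylation of the phenoxide followed by ester saponification in the same flask, the aryl MOM ether being stable to base and to the brief cold acidification.

Step 5
Reactants: 6 1-[2-hydroxy-6-(methoxymethoxy)phenyl]-2-methoxyethan-1-one; 9 4-(methoxymethoxy)benzoic acid
Product: 10 2-(methoxyacetyl)-3-(methoxymethoxy)phenyl 4-(methoxymethoxy)benzoate
Conditions: EDC·HCl, DMAP, CH2Cl2, rt
Reagents that add atoms: none
Why: Steglich esterification through the O-acylisourea and the acylpyridinium ion acylates the hydrogen-bonded phenol without an acid chloride or free HCl, so both acetals survive.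

Step 6
Reactants: 10 2-(methoxyacetyl)-3-(methoxymethoxy)phenyl 4-(methoxymethoxy)benzoate
Product: 12 4',5-dihydroxy-3-methoxyflavone, via diketone 11 (not isolated)
Conditions: KOt-Bu, THF, 0 °C → rt; then MeOH, conc. HCl, 60 °C
Reagents that add atoms: none
Why: Baker–Venkataraman rearrangement, in which the ketone enolate attacks the neighbouring aryl ester through a six-membered transition state to give the 1,3-diketone, followed by methanolic HCl, which removes both MOM groups and closes ring C by phenol attack on the aroyl carbonyl and loss of water (cyclodehydration) while no other acid-sensitive group is present.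

Step 7
Reactants: 12 4',5-dihydroxy-3-methoxyflavone; 13 prenyl bromide
Product: 14 5-hydroxy-3-methoxy-4'-prenyloxyflavone
Conditions: K2CO3, acetone, 50 °C
Reagents that add atoms: none
Why: Williamson ether synthesis in which K2CO3 ionises only the 4'-phenol, because the 5-OH is locked in a hydrogen bond to the C4 carbonyl and is less acidic and less nucleophilic, and SN2 attack at the primary allylic carbon gives the linear prenyl ether.

Step 8
Reactants: 14 5-hydroxy-3-methoxy-4'-prenyloxyflavone
Product: 15 3-methoxy-4'-prenyloxy-5-(triisopropylsilyloxy)flavone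
Conditions: TIPSOTf, 2,6-lutidine, CH2Cl2, 0 °C → rt
Reagents that add atoms: triisopropylsilyl trifluoromethanesulfonate (TIPSOTf), CC(C)[Si](OS(=O)(=O)C(F)(F)F)(C(C)C)C(C)C
Why: O-Silylation, for which the silyl triflate is electrophilic enough to reach the chelated 5-phenol, while the hindered pyridine base keeps the medium non-acidic for the prenyl ether.

Step 9
Reactants: 15 3-methoxy-4'-prenyloxy-5-(triisopropylsilyloxy)flavone
Product: 17 7-hydroxy-3-methoxy-4'-prenyloxy-5-(triisopropylsilyloxy)flavone, via C7 pinacol boronate 16 (not isolated)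
Conditions: [Ir(OMe)(cod)]2 (2.5 mol%), 4,4'-di-tert-butyl-2,2'-bipyridine (5 mol%), B2pin2 (1.0 equiv), THF, 70 °C; then NaBO3·4H2O, THF/H2O, rt
Reagents that add atoms: sodium perborate NaBO3 (used as the tetrahydrate), [Na+].[O-]OB=O
Why: The precatalyst [Ir(OMe)(cod)]2 (monovalent iridium), the bipyridine and B2pin2 form a tris(boryl) complex of trivalent iridium that cleaves an aromatic C–H bond, and C–B reductive elimination releases boronate 16; NaBO3 then adds to boron, the aryl group shifts from boron to oxygen, and hydrolysis gives the phenol. The closest known reaction type is the sterically governed arene C–H borylation with one-pot NaBO3 oxidation to the phenol, long established for 1,3-disubstituted and 1,2,3-trisubstituted benzenes. No ring is closed and no stereocentre is formed. The step needs site selectivity for C7–H over C6–H, C8–H and the four C–H bonds of ring B, and the substrate secures it: C7–H alone has hydrogen on both neighbouring carbons, C6–H is screened by the triisopropylsilyl ether on O5, C8–H lies next to the ring oxygen O1, and every ring B C–H is ortho to C1' or to the prenyloxy group. Chemoselectivity is also needed: the trisubstituted prenyl alkene is too hindered for hydroboration here, the nucleophilic oxidant does not epoxidise it, and C3 carries no hydrogen.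

Step 10
Reactants: 17 7-hydroxy-3-methoxy-4'-prenyloxy-5-(triisopropylsilyloxy)flavone
Product: 18 5,7-dihydroxy-3-methoxy-4'-prenyloxyflavone
Conditions: TBAF, AcOH, THF, 0 °C → rt
Reagents that add atoms: none
Why: Fluoride-mediated desilylation, driven by the strong Si–F bond, frees the 5-phenol under buffered, non-acidic and non-reducing conditions, so the prenyl ether, the 3-methoxy group and the chromone stay intact.

Compound list
1 | resorcinol (benzene-1,3-diol) | Oc1cccc(O)c1 | starting material
2 | 1,3-bis(methoxymethoxy)benzene | COCOc1cccc(OCOC)c1 | intermediate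
3 | N,2-dimethoxy-N-methylacetamide | COCC(=O)N(C)OC | starting material
4 | [2,6-bis(methoxymethoxy)phenyl]lithium | [Li]c1c(OCOC)cccc1OCOC | intermediate (not isolated)
5 | 1-[2,6-bis(methoxymethoxy)phenyl]-2-methoxyethan-1-one | COCC(=O)c1c(OCOC)cccc1OCOC | intermediate
6 | 1-[2-hydroxy-6-(methoxymethoxy)phenyl]-2-methoxyethan-1-one | COCC(=O)c1c(O)cccc1OCOC | intermediate
7 | methyl 4-hydroxybenzoate | COC(=O)c1ccc(O)cc1 | starting material
8 | methyl 4-(methoxymethoxy)benzoate | COCOc1ccc(cc1)C(=O)OC | intermediate (not isolated)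
9 | 4-(methoxymethoxy)benzoic acid | COCOc1ccc(cc1)C(=O)O | intermediate
10 | 2-(methoxyacetyl)-3-(methoxymethoxy)phenyl 4-(methoxymethoxy)benzoate | COCC(=O)c1c(OCOC)cccc1OC(=O)c1ccc(OCOC)cc1 | intermediate
11 | 1-[2-hydroxy-6-(methoxymethoxy)phenyl]-2-methoxy-3-[4-(methoxymethoxy)phenyl]propane-1,3-dione (racemic, enolisable centre) | COCOc1ccc(cc1)C(=O)C(OC)C(=O)c1c(O)cccc1OCOC | intermediate (not isolated)
12 | 4',5-dihydroxy-3-methoxyflavone (5-hydroxy-2-(4-hydroxyphenyl)-3-methoxy-4H-chromen-4-one) | COc1c(-c2ccc(O)cc2)oc2cccc(O)c2c1=O | intermediate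
13 | prenyl bromide (1-bromo-3-methylbut-2-ene) | CC(C)=CCBr | starting material
14 | 5-hydroxy-3-methoxy-4'-prenyloxyflavone | COc1c(-c2ccc(OCC=C(C)C)cc2)oc2cccc(O)c2c1=O | intermediate
15 | 3-methoxy-4'-prenyloxy-5-(triisopropylsilyloxy)flavone | COc1c(-c2ccc(OCC=C(C)C)cc2)oc2cccc(O[Si](C(C)C)(C(C)C)C(C)C)c2c1=O | intermediate
16 | 3-methoxy-4'-prenyloxy-7-(4,4,5,5-tetramethyl-1,3,2-dioxaborolan-2-yl)-5-(triisopropylsilyloxy)flavone | COc1c(-c2ccc(OCC=C(C)C)cc2)oc2cc(B3OC(C)(C)C(C)(C)O3)cc(O[Si](C(C)C)(C(C)C)C(C)C)c2c1=O | intermediate (not isolated)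
17 | 7-hydroxy-3-methoxy-4'-prenyloxy-5-(triisopropylsilyloxy)flavone | COc1c(-c2ccc(OCC=C(C)C)cc2)oc2cc(O)cc(O[Si](C(C)C)(C(C)C)C(C)C)c2c1=O | intermediate
18 | 5,7-dihydroxy-3-methoxy-4'-prenyloxyflavone | COc1c(-c2ccc(OCC=C(C)C)cc2)oc2cc(O)cc(O)c2c1=O | target

Total step count: 10
Longest linear sequence: 9 steps (steps 1, 2, 3, 5, 6, 7, 8, 9 and 10 from resorcinol); step 4 is a one-step side branch that joins at step 5.

Steps most likely to fail

Step 9. Site selectivity may erode, with borylation leaking to C6, C8 or ring B. The prenyl alkene may be consumed by hydroboration with the pinacolborane formed during the reaction. Turnover may also stall if the chromone binds the catalyst.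

The fallback gives up the late C–H oxygenation and carries the C7 oxygen from the start. It sets out from amide 3 and acid 9 and comes back at target 18. Commercial phloroglucinol is converted with NaH and MOMCl into 1,3,5-tris(methoxymethoxy)benzene F1. Lithiation with n-BuLi and acylation with 3 should give 2-methoxy-1-[2,4,6-tris(methoxymethoxy)phenyl]ethan-1-one F2. I2 in MeOH frees one ortho phenol to give 1-[2-hydroxy-4,6-bis(methoxymethoxy)phenyl]-2-methoxyethan-1-one F3. EDC·HCl and DMAP join F3 to 9 as 2-(methoxyacetyl)-3,5-bis(methoxymethoxy)phenyl 4-(methoxymethoxy)benzoate F4. KOt-Bu then methanolic HCl lead through the diketone 1-[2-hydroxy-4,6-bis(methoxymethoxy)phenyl]-2-methoxy-3-[4-(methoxymethoxy)phenyl]propane-1,3-dione F5 to 5,7-dihydroxy-2-(4-hydroxyphenyl)-3-methoxy-4H-chromen-4-one F6. The most acidic hydroxyl, 7-OH, is silylated selectively with TIPSCl and imidazole in DMF at 0 °C to give 5-hydroxy-2-(4-hydroxyphenyl)-3-methoxy-7-(triisopropylsilyloxy)-4H-chromen-4-one F7. A Mitsunobu etherification of the 4'-OH with 3-methylbut-2-en-1-ol (PPh3, DIAD, THF) gives 5-hydroxy-3-methoxy-4'-prenyloxy-7-(triisopropylsilyloxy)flavone F8. TBAF with AcOH then gives 18.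

Step 8. Silylation of the hydrogen-bonded, peri-hindered 5-phenol may stay incomplete, or the silyl ether may be lost during purification.

The fallback replaces silylation by acylation and the fluoride endgame by methanolysis. It sets out from 14 and comes back at 18. NaH and pivaloyl chloride in THF should give 3-methoxy-4-oxo-2-[4-(prenyloxy)phenyl]-4H-chromen-5-yl pivalate F9. The same borylation and NaBO3 oxidation would pass through 3-methoxy-4-oxo-2-[4-(prenyloxy)phenyl]-7-(4,4,5,5-tetramethyl-1,3,2-dioxaborolan-2-yl)-4H-chromen-5-yl pivalate F10 to 7-hydroxy-3-methoxy-4-oxo-2-[4-(prenyloxy)phenyl]-4H-chromen-5-yl pivalate F11. K2CO3 in MeOH at rt then removes the ester to give 18. Any ester lost during the oxidation converges on the same product.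

Step 3. Cleavage may run on to the diol or stall short of completion, since the two acetals differ only through the hydrogen bond formed after the first cleavage.

The fallback separates the two events. It sets out from 5 and comes back at 6. HCl in MeOH at 50 °C removes both acetals to give 1-(2,6-dihydroxyphenyl)-2-methoxyethan-1-one F12. One equivalent of MOMCl with i-Pr2NEt in CH2Cl2 at 0 °C then etherifies a single phenol, because the remaining hydroxyl is held by the ketone, and gives 6.

Further compounds
F1 | step 9 | 1,3,5-tris(methoxymethoxy)benzene | COCOc1cc(OCOC)cc(OCOC)c1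
F2 | step 9 | 2-methoxy-1-[2,4,6-tris(methoxymethoxy)phenyl]ethan-1-one | COCC(=O)c1c(OCOC)cc(OCOC)cc1OCOC
F3 | step 9 | 1-[2-hydroxy-4,6-bis(methoxymethoxy)phenyl]-2-methoxyethan-1-one | COCC(=O)c1c(O)cc(OCOC)cc1OCOC
F4 | step 9 | 2-(methoxyacetyl)-3,5-bis(methoxymethoxy)phenyl 4-(methoxymethoxy)benzoate | COCC(=O)c1c(OCOC)cc(OCOC)cc1OC(=O)c1ccc(OCOC)cc1
F5 | step 9 | 1-[2-hydroxy-4,6-bis(methoxymethoxy)phenyl]-2-methoxy-3-[4-(methoxymethoxy)phenyl]propane-1,3-dione (racemic, not isolated) | COCOc1ccc(cc1)C(=O)C(OC)C(=O)c1c(O)cc(OCOC)cc1OCOC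
F6 | step 9 | 5,7-dihydroxy-2-(4-hydroxyphenyl)-3-methoxy-4H-chromen-4-one | COc1c(-c2ccc(O)cc2)oc2cc(O)cc(O)c2c1=O
F7 | step 9 | 5-hydroxy-2-(4-hydroxyphenyl)-3-methoxy-7-(triisopropylsilyloxy)-4H-chromen-4-one | COc1c(-c2ccc(O)cc2)oc2cc(O[Si](C(C)C)(C(C)C)C(C)C)cc(O)c2c1=O
F8 | step 9 | 5-hydroxy-3-methoxy-4'-prenyloxy-7-(triisopropylsilyloxy)flavone | COc1c(-c2ccc(OCC=C(C)C)cc2)oc2cc(O[Si](C(C)C)(C(C)C)C(C)C)cc(O)c2c1=O
F9 | step 8 | 3-methoxy-4-oxo-2-[4-(prenyloxy)phenyl]-4H-chromen-5-yl pivalate | COc1c(-c2ccc(OCC=C(C)C)cc2)oc2cccc(OC(=O)C(C)(C)C)c2c1=O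
F10 | step 8 | 3-methoxy-4-oxo-2-[4-(prenyloxy)phenyl]-7-(4,4,5,5-tetramethyl-1,3,2-dioxaborolan-2-yl)-4H-chromen-5-yl pivalate (not isolated) | COc1c(-c2ccc(OCC=C(C)C)cc2)oc2cc(B3OC(C)(C)C(C)(C)O3)cc(OC(=O)C(C)(C)C)c2c1=O
F11 | step 8 | 7-hydroxy-3-methoxy-4-oxo-2-[4-(prenyloxy)phenyl]-4H-chromen-5-yl pivalate | COc1c(-c2ccc(OCC=C(C)C)cc2)oc2cc(O)cc(OC(=O)C(C)(C)C)c2c1=O
F12 | step 3 | 1-(2,6-dihydroxyphenyl)-2-methoxyethan-1-one | COCC(=O)c1c(O)cccc1O
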